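Atom numbers follow the neolignan numbering of the target: C7, C8 and C9 are the propane chain on ring A, and primed numbers belong to ring B and its side chain.

Analysis of the target

The target 10 is a 2-aryl-3-(hydroxymethyl)-2,3-dihydrobenzofuran. Ring A (3,4,5-trimethoxyphenyl) sits on C7; ring B, the benzene fused to the heterocycle, carries the C5' methoxy group and the (E)-3-hydroxyprop-1-enyl chain at C1'; the five-membered oxygen ring consists of O4', C4', C3', C8 and C7. The only stereocentres are the neighbouring C7 (R) and C8 (S); ring A and the C9 hydroxymethyl group are trans on the dihydrofuran, which is also the more stable arrangement, and the side-chain alkene C7'=C8' is (E). The relative configuration is therefore the easy part; the hard part is the absolute configuration at C7, an ether carbon that is benzylic and para to a methoxy group, so it can ionise under acid and be scrambled. Further sensitive points are the cinnamyl alcohol (acid, oxidants) and, in any intermediate with C9 at the ester level, the acidic H8, whose removal by base can expel the ring B phenoxide and open the ring. Oxidative phenol coupling, the classical entry to this skeleton, is of no use here, since ring A has no free phenol and such couplings give racemates. The feature on which the plan rests is that the two bonds that make C7 and C8 stereogenic, C7–O4' and C8–C9, stand on adjacent carbons: removed together they leave a C7=C8 double bond, that is, an (E)-2-hydroxystilbene whose phenol oxygen is O4'. An anti addition of that oxygen and of a one-carbon unit across the (E)-alkene maps directly onto the trans relationship of the target.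

Retrosynthetic reasoning

10 to 9. Both primary alcohols of 10 are traced back to methyl esters in diester 9. No skeletal bond is cut. The gain is that the acid-sensitive allylic alcohol is released only in the last step, and that the side-chain alkene travels as an electron-poor acrylate, which matters for the step before. The forward reaction is a double hydride reduction that has to give 1,2-reduction at the cinnamate and must not disturb C7 or C8.

9 to 8. In 9 the C7–O4' and C8–C9 bonds are cut together. This opens the dihydrofuran, removes both stereocentres and leads to the achiral hydroxystilbene 8. Cutting here is preferred to cutting C7–C8 or C4'–O4' because nothing stereogenic has to be prepared beforehand: the whole stereochemical problem is placed in one catalytic addition across an alkene of fixed (E)-geometry. The forward reaction has to add the phenol oxygen to C7 and a carbonyl carbon to C8 from opposite faces, choose one enantioface of the alkene, and intercept the carbon–palladium bond at C8 by carbonylation before β-hydride elimination can aromatise the new ring. It must also leave the acrylate alkene alone.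

8 to 7. The free phenol of 8 is masked as a methoxymethyl ether in 7. A free ortho phenoxide would deactivate the aldehyde in the olefination that builds the stilbene, so the phenol is protected from the start and unmasked directly before the key step. An acetal is chosen because it is inert to base and to the palladium–amine conditions of the cross-coupling, and because it is cleaved in acidic methanol, where the methyl ester cannot change.

7 to 5 and 6. The C1'–C7' bond of the side chain is cut to aryl bromide 5 and methyl acrylate 6 (Heck logic). The bromine is already present in the commercial aldehyde 1, para to the phenol oxygen, so no regiochemical question arises. The coupling is placed after the stilbene olefination so that the phosphonate carbanion never meets a Michael acceptor.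

5 to 2 and 4. The stilbene bond C7=C8 is cut to aldehyde 2 and benzylic phosphonate 4. A phosphonate olefination is preferred to a phosphonium ylide because it gives the (E)-stilbene, and the (E)-geometry is what later becomes the trans relationship of C7 and C8. The polarity (aldehyde on ring B, phosphonate on ring A) follows from what can be bought.

2 to 1, and 4 to 3. Aldehyde 2 is the methoxymethyl ether of 1, and 4 comes from chloride 3 by an Arbuzov reaction. Compounds 1, 3 and 6 are commercial.

Alternatives that were turned down

Alternative 1: Here ring B is not bought but built. The C3'–C4' and C5'–C6' bonds are cut, which leads back to the acyclic ynol ether A1: O4' already sits on C7 as an ethynyl ether, and C8 carries a 2-furyl group that supplies C3', C2', C1' and C6'. In the forward direction Ph3PAuNTf2 activates the alkyne, furan C2 adds to the oxygen-bearing alkyne carbon, and opening and reclosure of the furan should give phenol A2. Ring B and the dihydrofuran form together, with a new hydroxyl at C5'.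
- For it: the key step is a reagent-free isomerisation under neutral conditions. Both stereocentres are already present in A1 and are not touched, so the ring-forming step carries no stereochemical risk, and with C9 at the alcohol level no base-labile H8 exists. On these points it is stronger than the chosen route.
- Against it: the two stereocentres of A1 must be made first by separate acyclic stereocontrol. Ynol ethers of secondary benzylic alcohols are fragile (sigmatropic rearrangement, hydration) and hard to install on a hindered alcohol. A2 is still far from the target: the C5' phenol must be methylated, the two primary silyl ethers at C9 and C7' must be told apart, and C7' must be oxidised, extended by two carbons and reduced.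
- Comparison: the count would run well into double figures against seven steps here. The chosen route pays for its brevity with an unproven enantioselective step, but it sets the ring and both stereocentres at once from an achiral precursor that is five routine steps from commercial material.

Alternative 2: The aryl ether bond C4'–O4' is cut last. Bromo alcohol A3, in which C7 and C8 are set as a syn aldol pair, is cyclised to A4 with CuI, 1,10-phenanthroline and Cs2CO3 (intramolecular Ullmann-type etherification), with retention at both centres because neither is involved in the bond formation.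
- For it: the stereocentres come from an auxiliary-controlled aldol reaction of predictable sense, and the ring closure is known chemistry. In certainty of the stereochemical outcome it is clearly stronger than the chosen route.
- Against it: a stoichiometric auxiliary, its reductive removal and a selective protection all precede the cyclisation. The bromide to be displaced is flanked on both sides (C5' methoxy and the branched C8 chain), and a secondary benzylic alkoxide under hot copper catalysis can be oxidised or eliminated. A4 also has no substituent at C1', so the three-carbon chain must be introduced afterwards by electrophilic substitution on ring B, in competition with the very electron-rich ring A, and then built up by olefination, reduction and desilylation.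
- Comparison: roughly twice the step count and a late regiochemical problem. The chosen route offers a ring B whose four substituents are all in place from compound 1, and a catalytic rather than auxiliary-based source of chirality.

Alternative 3: The C7–C8 bond is cut. Aryldiazoacetate A5 carries ring A as a benzyl ether on O4'. It is decomposed by Rh2(S-PTTL)4, and the carbene at C8 inserts into the benzylic C7–H bond to give the cis ester A6.
- For it: this is a known reaction class with high enantio- and cis-selectivity on this very ring system. In precedent it is the strongest of all four strategies.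
- Against it: it delivers the cis ester, so C8 has to be epimerised with base afterwards, which is exactly the operation in which phenoxide expulsion can erase C7. The arylacetate has to be made by homologation and then converted into a diazo compound. The acrylate must be attached after the stereocentres exist, by a hot, basic palladium coupling on a base-sensitive ester.
- Comparison: about ten steps against seven. The chosen route should give the trans ester directly, with the side chain already in place, and needs no diazo intermediate. Because Alternative 3 rests on known chemistry, it is kept as the fallback for the key step.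

Key step: step 6

Assumption: which enantiomer of the bis(oxazoline) ligand directs oxygen to the face of the alkene that gives (7R) cannot be derived with certainty; the route is written with whichever one delivers 9, and both are commercially available.

Step 1
Reactants: 1 5-bromo-2-hydroxy-3-methoxybenzaldehyde
Product: 2 5-bromo-3-methoxy-2-(methoxymethoxy)benzaldehyde
Conditions: MOMCl, i-Pr2NEt, CH2Cl2, 0 °C to rt
Reagents that add atoms: chloromethyl methyl ether, COCCl
Why: O-alkylation of the phenol to a methoxymethyl acetal; the hydrogen-bonded salicylaldehyde phenol is acidic enough for the amine base, and the aldehyde and the aryl bromide are not touched.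

Step 2
Reactants: 3 3,4,5-trimethoxybenzyl chloride
Product: 4 diethyl (3,4,5-trimethoxybenzyl)phosphonate
Conditions: P(OEt)3 (neat), 140 °C
Reagents that add atoms: triethyl phosphite, CCOP(OCC)OCC
Why: Michaelis–Arbuzov reaction; the electron-rich benzylic chloride is a good substrate for displacement by phosphorus, and the chloroethane formed leaves the hot mixture, which drives the dealkylation.

Step 3
Reactants: 4 diethyl (3,4,5-trimethoxybenzyl)phosphonate; 2 5-bromo-3-methoxy-2-(methoxymethoxy)benzaldehyde
Product: 5 5-bromo-1-methoxy-2-(methoxymethoxy)-3-[(E)-2-(3,4,5-trimethoxyphenyl)ethenyl]benzene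
Conditions: KOtBu, THF, 0 °C; then 2, 0 °C to rt
Reagents that add atoms: none
Why: Horner–Wadsworth–Emmons olefination; benzylic phosphonate carbanions add reversibly to aromatic aldehydes and should give the (E)-stilbene. The aldehyde cannot enolise, and the acetal and the aryl bromide are inert to the base.

Step 4
Reactants: 5 5-bromo-1-methoxy-2-(methoxymethoxy)-3-[(E)-2-(3,4,5-trimethoxyphenyl)ethenyl]benzene; 6 methyl acrylate
Product: 7 methyl (E)-3-{3-methoxy-4-(methoxymethoxy)-5-[(E)-2-(3,4,5-trimethoxyphenyl)ethenyl]phenyl}prop-2-enoate
Conditions: Pd(OAc)2, P(o-tol)3, Et3N, DMF, 100 °C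
Reagents that add atoms: none
Why: Mizoroki–Heck reaction; oxidative addition at the aryl bromide, insertion of the acrylate with the aryl group going to the β-carbon and syn β-hydride elimination should give the (E)-cinnamate. The internal 1,2-diaryl alkene is far less reactive toward carbopalladation than the terminal acrylate.

Step 5
Reactants: 7 methyl (E)-3-{3-methoxy-4-(methoxymethoxy)-5-[(E)-2-(3,4,5-trimethoxyphenyl)ethenyl]phenyl}prop-2-enoate
Product: 8 methyl (E)-3-{4-hydroxy-3-methoxy-5-[(E)-2-(3,4,5-trimethoxyphenyl)ethenyl]phenyl}prop-2-enoate
Conditions: HCl (cat.), MeOH–THF, 45 °C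
Reagents that add atoms: none
Why: acid-catalysed acetal exchange; methanol traps the oxocarbenium ion as dimethoxymethane and frees the phenol. Because the solvent is methanol, the methyl ester cannot be altered by transesterification.

Step 6
Reactants: 8 methyl (E)-3-{4-hydroxy-3-methoxy-5-[(E)-2-(3,4,5-trimethoxyphenyl)ethenyl]phenyl}prop-2-enoate
Product: 9 methyl (2R,3R)-7-methoxy-5-[(E)-3-methoxy-3-oxoprop-1-enyl]-2-(3,4,5-trimethoxyphenyl)-2,3-dihydro-1-benzofuran-3-carboxylate (trans)
Conditions: Pd(OCOCF3)2 (10 mol %), 2,2'-(propane-2,2-diyl)bis(4-phenyl-4,5-dihydro-1,3-oxazole) (12 mol %, as the single enantiomer that gives the (2R,3R)-ester), p-benzoquinone (1.5 equiv), CO (1–5 bar), MeOH–CH2Cl2, −20 to 0 °C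
Reagents that add atoms: carbon monoxide, [C-]#[O+]; methanol, CO
Why: Proposed new method: the electrophilic bis(oxazoline) complex of Pd(OCOCF3)2 is expected to bind the electron-rich stilbene alkene of 8, the phenol oxygen then attacks C7 on the face opposite the metal, and the resulting C8–palladium bond (benzylic to ring B) inserts CO with retention before methanol cleaves the acyl–palladium bond, while p-benzoquinone returns zerovalent palladium to divalent palladium. The closest known reaction types are the oxidative cyclisation of 2-hydroxystilbenes to 2-arylbenzofurans with divalent palladium, which shares the oxypalladation but ends in β-hydride elimination, and the enantioselective intramolecular alkoxycarbonylation of alkenols under this same catalyst–oxidant–CO–methanol combination; what has not been shown is the two together on a stilbene. The dihydrofuran closes in a 5-endo-trig mode, tolerable here because the nucleophile adds to a metal-bound alkene that can slip toward C8 as positive charge builds at C7 next to the trimethoxyphenyl ring. C7 is controlled by the chiral ligand, which decides which alkene face carries palladium and hence which face is open to oxygen. C8 is controlled by C7 through the (E)-geometry, the anti addition and the retentive CO insertion, which together should give the trans ester. The step needs CO capture to beat β-hydride elimination of H7, which lies cis to palladium after anti addition, and to beat CO insertion into a palladium–phenoxide bond, which would lead toward a lactone. The CO atmosphere, a chelating ligand that leaves no free cis site, and the low temperature are meant to secure this. The acrylate alkene is electron-poor, binds divalent palladium weakly and has no nucleophile within reach, so it should remain untouched.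

Step 7
Reactants: 9 methyl (2R,3R)-7-methoxy-5-[(E)-3-methoxy-3-oxoprop-1-enyl]-2-(3,4,5-trimethoxyphenyl)-2,3-dihydro-1-benzofuran-3-carboxylate (trans)
Product: 10 (E)-3-[(2R,3S)-3-(hydroxymethyl)-7-methoxy-2-(3,4,5-trimethoxyphenyl)-2,3-dihydro-1-benzofuran-5-yl]prop-2-en-1-ol, the target (7R,8S,7'E)
Conditions: i-Bu2AlH (6 equiv), CH2Cl2, −78 to −20 °C; aq. potassium sodium tartrate
Reagents that add atoms: none
Why: ester reduction with an electrophilic aluminium hydride; both esters should go to primary alcohols, the cinnamate by 1,2-reduction. The medium is not basic and the temperature is low, so neither removal of H8 nor ionisation at C7 is expected, and both stereocentres should be carried through (the descriptor at C8 changes from R to S only because the substituent priorities change).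

Compound list

1 | 5-bromo-2-hydroxy-3-methoxybenzaldehyde | COc1cc(Br)cc(C=O)c1O | starting material
2 | 5-bromo-3-methoxy-2-(methoxymethoxy)benzaldehyde | COCOc1c(OC)cc(Br)cc1C=O | intermediate
3 | 3,4,5-trimethoxybenzyl chloride | COc1cc(CCl)cc(OC)c1OC | starting material
4 | diethyl (3,4,5-trimethoxybenzyl)phosphonate | CCOP(=O)(Cc1cc(OC)c(OC)c(OC)c1)OCC | intermediate
5 | 5-bromo-1-methoxy-2-(methoxymethoxy)-3-[(E)-2-(3,4,5-trimethoxyphenyl)ethenyl]benzene | COCOc1c(OC)cc(Br)cc1/C=C/c1cc(OC)c(OC)c(OC)c1 | intermediate
6 | methyl acrylate | C=CC(=O)OC | starting material
7 | methyl (E)-3-{3-methoxy-4-(methoxymethoxy)-5-[(E)-2-(3,4,5-trimethoxyphenyl)ethenyl]phenyl}prop-2-enoate | COCOc1c(OC)cc(/C=C/C(=O)OC)cc1/C=C/c1cc(OC)c(OC)c(OC)c1 | intermediate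
8 | methyl (E)-3-{4-hydroxy-3-methoxy-5-[(E)-2-(3,4,5-trimethoxyphenyl)ethenyl]phenyl}prop-2-enoate | COC(=O)/C=C/c1cc(OC)c(O)c(/C=C/c2cc(OC)c(OC)c(OC)c2)c1 | intermediate
9 | methyl (2R,3R)-7-methoxy-5-[(E)-3-methoxy-3-oxoprop-1-enyl]-2-(3,4,5-trimethoxyphenyl)-2,3-dihydro-1-benzofuran-3-carboxylate (trans) | COc1cc([C@@H]2Oc3c(OC)cc(/C=C/C(=O)OC)cc3[C@H]2C(=O)OC)cc(OC)c1OC | intermediate
10 | (E)-3-[(2R,3S)-3-(hydroxymethyl)-7-methoxy-2-(3,4,5-trimethoxyphenyl)-2,3-dihydro-1-benzofuran-5-yl]prop-2-en-1-ol | COc1cc([C@@H]2Oc3c(OC)cc(/C=C/CO)cc3[C@H]2CO)cc(OC)c1OC | target

Total step count: 7. Longest linear sequence: 6 steps (1 to 2 to 5 to 7 to 8 to 9 to 10; the two-step branch 3 to 4 joins in step 3).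

Steps least certain to work

Step 6 (key step, the one step that goes beyond known chemistry). Four processes could defeat it:
- β-Hydride elimination at the C8–palladium intermediate may outrun CO insertion, which would aromatise the new ring and erase both stereocentres.
- CO may insert into a palladium–phenoxide bond and acylpalladation may follow, diverting the substrate into a six-membered lactone manifold.
- Enantioface discrimination may be poor, because both alkene substituents are aryl groups and the ligand has little more than the tethered phenol to tell the faces apart.
- Partial syn oxypalladation may occur. It would appear as the C8 epimer, methyl (2R,3S)-7-methoxy-5-[(E)-3-methoxy-3-oxoprop-1-enyl]-2-(3,4,5-trimethoxyphenyl)-2,3-dihydro-1-benzofuran-3-carboxylate (cis) F1. This alone would be corrected without leaving the route, by brief equilibration with catalytic NaOMe in MeOH at 0 °C to the trans ester 9. The treatment must be kept short, since the same enolate can expel the ring B phenoxide, which here is a good leaving group because of the para acrylate.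

Fallback, known chemistry only, setting out from 1 and 3 and coming back to the route at 9: compound 1 would be O-alkylated with 3 (K2CO3, DMF, 60 °C) to 5-bromo-3-methoxy-2-[(3,4,5-trimethoxybenzyl)oxy]benzaldehyde F2. Reductive cyanation with p-toluenesulfonylmethyl isocyanide (KOtBu, DME, −30 °C, then MeOH, reflux; van Leusen reaction) would give {5-bromo-3-methoxy-2-[(3,4,5-trimethoxybenzyl)oxy]phenyl}acetonitrile F3. Hydrolysis (KOH, aq. EtOH, reflux) would give {5-bromo-3-methoxy-2-[(3,4,5-trimethoxybenzyl)oxy]phenyl}acetic acid F4, and methylation (MeI, K2CO3, DMF) would give methyl {5-bromo-3-methoxy-2-[(3,4,5-trimethoxybenzyl)oxy]phenyl}acetate F5. Diazo transfer (4-acetamidobenzenesulfonyl azide, DBU, MeCN, 0 °C) would give methyl 2-{5-bromo-3-methoxy-2-[(3,4,5-trimethoxybenzyl)oxy]phenyl}-2-diazoacetate F6, the same compound as A5. Enantioselective intramolecular carbene C–H insertion with Rh2(S-PTTL)4 (toluene, −60 °C; the catalyst antipode if the sense is opposite) would give methyl (2R,3S)-5-bromo-7-methoxy-2-(3,4,5-trimethoxyphenyl)-2,3-dihydro-1-benzofuran-3-carboxylate (cis) F7, the same compound as A6. Equilibration at C8 (NaOMe, MeOH, 0 °C) would give methyl (2R,3R)-5-bromo-7-methoxy-2-(3,4,5-trimethoxyphenyl)-2,3-dihydro-1-benzofuran-3-carboxylate (trans) F8, and a Heck reaction of F8 with 6 (Pd(OAc)2, P(o-tol)3, Et3N, DMF, 90 °C) would give 9.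

Step 5. The acid that removes the acetal may also protonate the electron-rich stilbene at C8. The cation at C7, stabilised by ring A, would then be captured by the newly freed phenol, and the key-step substrate would be consumed in a racemic ring closure that lacks C9. Fallback, setting out from 1 and 4 and coming back at 8: the protecting group would be dispensed with. The potassium phenoxide of 1 would be olefinated directly with 4 (KOtBu, 2.5 equiv, DMF, 0 °C to rt) to 4-bromo-2-methoxy-6-[(E)-2-(3,4,5-trimethoxyphenyl)ethenyl]phenol F9. This olefination is slower because the phenoxide deactivates the aldehyde, which is why it is not the main line, but it needs no acid at any point. A Heck reaction of F9 with 6 (Pd(OAc)2, P(o-tol)3, Et3N, DMF, 100 °C) would then give 8.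

Step 4. Oxidative addition into a bromide that stands para to an alkoxy group is slow, so the catalyst may decompose before conversion is complete, and at the higher temperatures then needed carbopalladation of the stilbene could begin. Fallback, setting out from 5 and coming back at 7, without any cross-coupling: bromine–lithium exchange (n-BuLi, THF, −78 °C) and formylation with DMF would give 3-methoxy-4-(methoxymethoxy)-5-[(E)-2-(3,4,5-trimethoxyphenyl)ethenyl]benzaldehyde F10. A second Horner–Wadsworth–Emmons reaction, with trimethyl phosphonoacetate (NaH, THF, 0 °C), would give 7.

Step 3. Addition to the electron-rich, ortho-alkoxy aldehyde may be sluggish and the (E)-selectivity incomplete. Any (Z)-alkene would be carried into the cis series by the anti addition of step 6. Fallback, setting out from 2 and coming back at 5: Wittig methylenation of 2 (Ph3PCH3Br, KOtBu, THF, 0 °C) would give 5-bromo-1-ethenyl-3-methoxy-2-(methoxymethoxy)benzene F11. A Heck reaction of F11 with commercial 5-iodo-1,2,3-trimethoxybenzene under ligand-free phase-transfer conditions (Pd(OAc)2, n-Bu4NCl, NaHCO3, DMF, 60 °C), in which the iodide reacts well before the bromide, would give 5 with the (E)-geometry fixed by the syn β-hydride elimination.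

Steps 1, 2 and 7 are routine for this class of compound; step 7 only has to be kept cold.

Further compounds

F1 | step 6 | methyl (2R,3S)-7-methoxy-5-[(E)-3-methoxy-3-oxoprop-1-enyl]-2-(3,4,5-trimethoxyphenyl)-2,3-dihydro-1-benzofuran-3-carboxylate (cis) | COc1cc([C@@H]2Oc3c(OC)cc(/C=C/C(=O)OC)cc3[C@@H]2C(=O)OC)cc(OC)c1OC
F2 | step 6 | 5-bromo-3-methoxy-2-[(3,4,5-trimethoxybenzyl)oxy]benzaldehyde | COc1cc(Br)cc(C=O)c1OCc1cc(OC)c(OC)c(OC)c1
F3 | step 6 | {5-bromo-3-methoxy-2-[(3,4,5-trimethoxybenzyl)oxy]phenyl}acetonitrile | COc1cc(Br)cc(CC#N)c1OCc1cc(OC)c(OC)c(OC)c1
F4 | step 6 | {5-bromo-3-methoxy-2-[(3,4,5-trimethoxybenzyl)oxy]phenyl}acetic acid | COc1cc(Br)cc(CC(=O)O)c1OCc1cc(OC)c(OC)c(OC)c1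
F5 | step 6 | methyl {5-bromo-3-methoxy-2-[(3,4,5-trimethoxybenzyl)oxy]phenyl}acetate | COC(=O)Cc1cc(Br)cc(OC)c1OCc1cc(OC)c(OC)c(OC)c1
F6 | step 6 | methyl 2-{5-bromo-3-methoxy-2-[(3,4,5-trimethoxybenzyl)oxy]phenyl}-2-diazoacetate | COC(=O)C(=[N+]=[N-])c1cc(Br)cc(OC)c1OCc1cc(OC)c(OC)c(OC)c1
F7 | step 6 | methyl (2R,3S)-5-bromo-7-methoxy-2-(3,4,5-trimethoxyphenyl)-2,3-dihydro-1-benzofuran-3-carboxylate (cis) | COc1cc([C@@H]2Oc3c(OC)cc(Br)cc3[C@@H]2C(=O)OC)cc(OC)c1OC
F8 | step 6 | methyl (2R,3R)-5-bromo-7-methoxy-2-(3,4,5-trimethoxyphenyl)-2,3-dihydro-1-benzofuran-3-carboxylate (trans) | COc1cc([C@@H]2Oc3c(OC)cc(Br)cc3[C@H]2C(=O)OC)cc(OC)c1OC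
F9 | step 5 | 4-bromo-2-methoxy-6-[(E)-2-(3,4,5-trimethoxyphenyl)ethenyl]phenol | COc1cc(Br)cc(/C=C/c2cc(OC)c(OC)c(OC)c2)c1O
F10 | step 4 | 3-methoxy-4-(methoxymethoxy)-5-[(E)-2-(3,4,5-trimethoxyphenyl)ethenyl]benzaldehyde | COCOc1c(OC)cc(C=O)cc1/C=C/c1cc(OC)c(OC)c(OC)c1
F11 | step 3 | 5-bromo-1-ethenyl-3-methoxy-2-(methoxymethoxy)benzene | COCOc1c(OC)cc(Br)cc1C=C
A1 | alternative 1 | tert-butyl{[(2S,3R)-2-[4-({[tert-butyl(dimethyl)silyl]oxy}methyl)furan-2-yl]-3-(ethynyloxy)-3-(3,4,5-trimethoxyphenyl)propyl]oxy}dimethylsilane | C#CO[C@@H](c1cc(OC)c(OC)c(OC)c1)[C@H](CO[Si](C)(C)C(C)(C)C)c1cc(CO[Si](C)(C)C(C)(C)C)co1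
A2 | alternative 1 | (2R,3S)-3,5-bis({[tert-butyl(dimethyl)silyl]oxy}methyl)-2-(3,4,5-trimethoxyphenyl)-2,3-dihydro-1-benzofuran-7-ol | COc1cc([C@@H]2Oc3c(O)cc(CO[Si](C)(C)C(C)(C)C)cc3[C@H]2CO[Si](C)(C)C(C)(C)C)cc(OC)c1OC
A3 | alternative 2 | (1R,2S)-2-(2-bromo-3-methoxyphenyl)-3-{[tert-butyl(dimethyl)silyl]oxy}-1-(3,4,5-trimethoxyphenyl)propan-1-ol | COc1cc([C@H](O)[C@H](CO[Si](C)(C)C(C)(C)C)c2cccc(OC)c2Br)cc(OC)c1OC
A4 | alternative 2 | tert-butyl{[(2R,3S)-7-methoxy-2-(3,4,5-trimethoxyphenyl)-2,3-dihydro-1-benzofuran-3-yl]methoxy}dimethylsilane (trans) | COc1cc([C@@H]2Oc3c(OC)cccc3[C@H]2CO[Si](C)(C)C(C)(C)C)cc(OC)c1OC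
A5 | alternative 3 | methyl 2-{5-bromo-3-methoxy-2-[(3,4,5-trimethoxybenzyl)oxy]phenyl}-2-diazoacetate | COC(=O)C(=[N+]=[N-])c1cc(Br)cc(OC)c1OCc1cc(OC)c(OC)c(OC)c1
A6 | alternative 3 | methyl (2R,3S)-5-bromo-7-methoxy-2-(3,4,5-trimethoxyphenyl)-2,3-dihydro-1-benzofuran-3-carboxylate (cis) | COc1cc([C@@H]2Oc3c(OC)cc(Br)cc3[C@@H]2C(=O)OC)cc(OC)c1OC
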